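Count the chains.

    free monomer + initiator → living end + monomer in chains (k1 = 0.0097 M⁻¹ s⁻¹)
    free monomer + living end → monomer in chains + living end, rate k2*[living end]*[free monomer] (k2 = 0.12 M⁻¹ s⁻¹)
    free monomer → uncatalysed product (k3 = 3.1 × 10⁻⁵ s⁻¹)
    living end + monomer in chains → dead end (k4 = 3.1 × 10⁻⁴ M⁻¹ s⁻¹)

free monomer 0.80 M; initiator 8.3 mol%; time 20 min

1. whether the average number of monomer units in a chain (chains begun, living or dead) reaches 7.0 by 20 min (yes / no)
2. average number of monomer units in a chain (chains begun, living or dead) at 20 min

- the average divides the monomer in chains by the number of chains begun, living and dead together
- run time (flask): 20 min

Minutes of the meeting on this flask. I opened by saying that each chain begun costs one initiator, whether its end stays living or dies, so the length asked for is monomer in chains over initiator used. The initiator charge is n = 0.0664 M.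

I then set out the race between initiation and growth for free monomer. Let y be the first step's constant times the time integral of the free monomer concentration. Initiator falls as exp(-y), and the used share is f = one minus exp(-y). Taking every chain begun as still living and free monomer as fully consumed, the balance of free monomer gives y = f + (b - f)/R. Here b = 12.0 is the charge ratio of free monomer to initiator, and R = 12.4 is the growth constant over the initiation constant.

A colleague objected that two other steps spoil this balance. I answered that, per free monomer, the uncatalysed step is far slower than growth on n chains, and that the termination constant is far smaller than the growth constant, so I dropped both.

Since f stands on both sides, we iterated from f = one and got 0.849, 0.827, then 0.823. We carried this f, the share of the initiator charge used at complete consumption of free monomer. My own length, free monomer charge over f times n, is 14.6, and my answer on the wanted length is yes.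

The forecast was read next: yes, and a length of 14.2, “with only about 82% of the initiator used”. My figure, which charges no losses, stands above it.

The simulation answers yes, with a length of 14.3 at 20 min.

In this flask at 3.18 min, free monomer has a half-life of 2.2 min by chain growth, shorter than the 3.1 min of initiator by initiation; at 20.0 min free monomer, the limiting reagent, stands at 0.12% of its charge and initiator at 17%, a used share of 83.0% against f = 0.823. In a second flask with half the free monomer and the initiator concentration kept, going round from that f gives 0.712, 0.681, 0.671, hence a length of 8.97, and the run of that flask ends at a length of 8.82.

The numbers come from no measurement; what happens was integrated by code.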